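Time is the one difference between winter and dawn: the same charge, read at 40 h and at 12 h.

| setting | north | south-west | west | winter | dawn |
|---|---|---|---|---|---|
| E | 0.034 M | 0.075 M | 0.050 M | 0.050 M | 0.050 M |
| J | 2.5 mM | 2.5 mM | 3.8 mM | 2.5 mM | 2.5 mM |
| remark | run made earlier | run made earlier | run made earlier |  |  |
| time |  |  |  | 40 h | 12 h |

- north (time / h: D / %): 2.50: 1.0; 8.00: 4.7; 15.0: 8.4; 20.0: 11.3; 30.0: 13.4; 40.0: 13.6
- south-west (time / h: D / %): 6.00: 5.4; 12.0: 11.7; 20.0: 16.5; 25.0: 19.4; 30.0: 20.4; 40.0: 21.9
- west (time / h: D / %): 3.00: 1.9; 6.00: 5.9; 12.0: 13.0; 20.0: 18.5; 40.0: 22.8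

(each reading ± 0.5 percentage points)

- the average divides the monomer in chains by the number of chains begun, living and dead together
- what was read earlier has a scatter of 0.5 percentage points, one standard deviation
- the earlier runs do not show the number of chains; that part of a forecast is a guess

* which of the two ends with the longer chains by the average number of monomer units in a chain (chains begun, living or dead) ("neither" if they lie within 10 %) (winter / dawn / neither)
* average number of monomer units in a chain (chains begun, living or dead) at the end, winter
* average number of monomer units in a chain (chains begun, living or dead) at the end, dawn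

**A puzzle.** The north run ends with D at 13.6 % of the E charged, yet its [J] was charged at 7.35 % of its [E]. South-west is sharper: 16.4 mM of D at 40.0 h from 2.5 mM of J. Both can stand because D counts monomer units in chains, so J acts as an initiator and not as a limiting reagent. If one J begins at most one chain, south-west averages at least 6.56 units.

**Powers of E.** In logarithms, the amount of D against charged [E], from north to south-west, has a slope of 1.60 at 40.0 h. North, taken between its readings at 8.00 h and 15.0 h, holds 2.32 mM of D at 12 h, and from there to south-west the slope is 1.68. Both slopes are readings and carry the scatter. At 0.050 M of E they give 8.58 mM of D for winter and 4.43 mM for dawn.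

**The floor.** Dawn's floor length, the D formed per J charged, is 1.77; winter's is 3.43. This reckoning puts winter ahead if chains begun grow by less than a factor of 1.94 between the two times, and that is a guess.

**The forecast.** It gives winter, with 3.4 and 1.8, on the guess that “all J has started one chain by 12 h”; this reckoning holds those figures as floors, not as lengths.

**The result.** Winter reaches 7.58 and dawn 5.05, so winter ends longer.

    E + J → L + D (k = 1.10 M⁻¹ h⁻¹)
    E → Z (k = 0.0590 h⁻¹)
    E + L → D + L, rate k3*[L]*[E] (k = 19.0 M⁻¹ h⁻¹)
    J + D → X (k = 3.50 M⁻¹ h⁻¹)

**Above the floor.** Dawn stands at 2.85 times its floor, with L at 8.90 × 10⁻⁴ M, which is 35.6 % of the J charged, and J at 58.4 % of its charge. The neighbour of dawn charged with 0.085 M of E takes dawn's floor up the same slope, which gives a floor of 4.33. That flask ends at 8.24, 1.90 times this floor, with J at 38.5 % of its charge.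

(The readings stem from a simulated flask for an exercise; scatter was added.)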